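Ring A is cut from the flavonol: everything rests on a benzannulation onto the C4a=C8a bond shared by rings A and C, which in the precursor is the C2=C3 bond of a 4-pyranone. In one operation a Wolff rearrangement, ketene–ynol ether (2+2) cycloaddition and 4π/6π electrocyclic cascade should form C8–C8a, C7–C8, C5–C6 and C4a–C5. It exploits the 1,3-relation of O5 and O7 with C6 and C8 unsubstituted, and delivers O5 free (chelated to the C4 carbonyl) and O7 silylated for later sulfation. The precursor is a kojic-acid-derived 2-diazoacetyl-4-pyranone that already carries the benzylated C3 oxygen and the 4-benzyloxyphenyl ring B.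

Key step: step 7

Assumption: compounds 19 and 20 are drawn as neutral hydrogen sulfates, as in the target SMILES; in practice they would be handled as pyridinium or sodium salts and protonated only at the very end.

Step 1
Reactants: 1 kojic acid
Product: 2 2-bromo-3-hydroxy-6-(hydroxymethyl)-4H-pyran-4-one (6-bromokojic acid)
Conditions: NBS, MeCN, 0 °C to rt
Reagents that add atoms: N-bromosuccinimide, O=C1CCC(=O)N1Br
Why: Electrophilic bromination of the enolic hydroxypyranone should occur at C6 of kojic acid, the only free position ortho to the enol hydroxyl and the site where kojic acid is known to take up halogens and other electrophiles.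

Step 2
Reactants: 2 2-bromo-3-hydroxy-6-(hydroxymethyl)-4H-pyran-4-one
Product: 3 3-(benzyloxy)-2-bromo-6-(hydroxymethyl)-4H-pyran-4-one
Conditions: BnBr, K2CO3, DMF, rt
Reagents that add atoms: benzyl bromide, BrCc1ccccc1
Why: Williamson ether synthesis in which carbonate ionises only the acidic enolic hydroxyl (the primary alcohol stays neutral) and the oxyanion is benzylated at room temperature, where displacement of the vinylogous acyl bromide is not expected to compete.

Step 3
Reactants: 3 3-(benzyloxy)-2-bromo-6-(hydroxymethyl)-4H-pyran-4-one, 4 4-(benzyloxy)phenylboronic acid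
Product: 5 3-(benzyloxy)-2-[4-(benzyloxy)phenyl]-6-(hydroxymethyl)-4H-pyran-4-one
Conditions: Pd(PPh3)4 (5 mol%), K2CO3, 1,4-dioxane/H2O, 85 °C
Reagents that add atoms: none
Why: Suzuki–Miyaura coupling in which the C–Br bond of the 2-bromo-4-pyranone, a vinylogous acyl bromide, should add readily to zerovalent palladium, and transmetalation with the electron-rich arylboronic acid followed by reductive elimination installs ring B while the free alcohol and the benzyl ether are tolerated.

Step 4
Reactants: 5 3-(benzyloxy)-2-[4-(benzyloxy)phenyl]-6-(hydroxymethyl)-4H-pyran-4-one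
Product: 6 5-(benzyloxy)-6-[4-(benzyloxy)phenyl]-4-oxo-4H-pyran-2-carboxylic acid
Conditions: TEMPO (cat.), PhI(OAc)2, MeCN/H2O, rt
Reagents that add atoms: water, O
Why: Oxoammonium (TEMPO) oxidation with PhI(OAc)2 as terminal oxidant takes the primary alcohol to the aldehyde and, through its hydrate, on to the carboxylic acid without touching benzyl ethers or the pyranone, paralleling the established oxidation of O-benzylkojic acid to O-benzylcomenic acid.

Step 5
Reactants: 6 5-(benzyloxy)-6-[4-(benzyloxy)phenyl]-4-oxo-4H-pyran-2-carboxylic acid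
Product: 8 2-diazo-1-{5-(benzyloxy)-6-[4-(benzyloxy)phenyl]-4-oxo-4H-pyran-2-yl}ethanone, via acid chloride 7 (not isolated)
Conditions: (COCl)2, cat. DMF, CH2Cl2, 0 °C to rt, evaporate; then Me3SiCHN2, THF/MeCN, 0 °C
Reagents that add atoms: (trimethylsilyl)diazomethane, C[Si](C)(C)C=[N+]=[N-]
Why: The acid chloride, formed under Vilsmeier catalysis and lacking α-hydrogens, C-acylates the diazoalkane in an Arndt–Eistert-type diazoketone synthesis with chloride removing the silyl group, and acylation at 0 °C should outrun dipolar addition of the reagent to the pyranone double bond.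

Step 6
Reactants: 9 lithium acetylide ethylenediamine complex (LiC≡CH·H2NCH2CH2NH2), 10 triisopropylsilyl trifluoromethanesulfonate
Product: 12 (triisopropylsilyloxy)acetylene, via lithium ethynolate 11 (not isolated)
Conditions: t-BuOOH, LiN(SiMe3)2, THF, −78 °C; then 9, −78 to 0 °C; then 10 (excess), −78 to 0 °C
Reagents that add atoms: tert-butyl hydroperoxide, CC(C)(C)OO
Why: Electrophilic oxygenation of a lithium acetylide by lithium tert-butyl peroxide (the acetylide carbon attacks the peroxide oxygen and expels tert-butoxide) should give ynolate 11, which the hard, bulky silyl triflate captures on oxygen at low temperature; the triflate is used in excess because liberated ethylenediamine also consumes it, and the ynol ether is used at once as a stock solution.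

Step 7
Reactants: 8 2-diazo-1-{5-(benzyloxy)-6-[4-(benzyloxy)phenyl]-4-oxo-4H-pyran-2-yl}ethanone, 12 (triisopropylsilyloxy)acetylene
Product: 17 3-(benzyloxy)-2-[4-(benzyloxy)phenyl]-5-hydroxy-7-(triisopropylsilyloxy)-4H-chromen-4-one, via pyranonylketene 13 (not isolated), via siloxycyclobutenone 14 (not isolated), via dienylketene 15 (not isolated), via 4aH-chromenedione tautomer 16 (not isolated)
Conditions: hν (blue LEDs, 440 nm), 12 (2.5 equiv), ClCH2CH2Cl, rt; then 80 °C
Reagents that add atoms: none
Why: Proposed new method: visible-light Wolff rearrangement of 8 expels N2 and shifts the pyranonyl group to the former diazo carbon (C8–C8a), giving ketene 13, whose carbonyl carbon is attacked by the nucleophilic CH terminus of the polarised ynol ether in a regioselective (2+2) cycloaddition (C5–C6 and C7–C8) to cyclobutenone 14; the closest known reaction type is the second-generation Danheiser benzannulation of alkenyl, aryl and heteroaryl diazoketones with siloxyalkynes, here asked to use the C2=C3 bond of a 4-pyranone as the ene partner. Heating opens 14 by reversible conrotatory 4π electrocyclic cleavage to dienylketene 15, and ring A is then closed by a thermal disrotatory 6π electrocyclisation that joins the ketene carbon to pyranone C3 (C4a–C5), the nucleophilic α-carbon of the vinylogous ester and therefore well matched to the electrophilic ketene. Enolisation of the diketone tautomer 16 is driven by aromatisation of ring A and by the hydrogen bond between the new C5 hydroxyl and the C4 carbonyl. No stereocentre survives, because the sp3 centres of 14 and 16 are lost on ring opening and tautomerisation. The selectivity needed is regiochemical: the siloxy group must end at C7, which the oxygen-induced polarisation of the alkyne secures, and closure can occur only at C3 because the other neighbour of the ketene-bearing carbon is the ring oxygen. Light of 440 nm should be absorbed by the diazo chromophore alone, which keeps the 3-benzyloxy-4-pyranone and the flavone product, both liable to γ-hydrogen abstraction from the OCH2Ph group under ultraviolet light, out of the photochemistry.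

Step 8
Reactants: 17 3-(benzyloxy)-2-[4-(benzyloxy)phenyl]-5-hydroxy-7-(triisopropylsilyloxy)-4H-chromen-4-one
Product: 18 3-(benzyloxy)-2-[4-(benzyloxy)phenyl]-5,7-dihydroxy-4H-chromen-4-one
Conditions: Bu4NF, AcOH, THF, 0 °C
Reagents that add atoms: none
Why: Fluoride attacks silicon and cleaves the aryl silyl ether (the acetic acid buffer keeps the liberated phenoxide protonated), leaving the benzyl ethers and the chelated C5 hydroxyl untouched.

Step 9
Reactants: 18 3-(benzyloxy)-2-[4-(benzyloxy)phenyl]-5,7-dihydroxy-4H-chromen-4-one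
Product: 19 3-(benzyloxy)-2-[4-(benzyloxy)phenyl]-5-hydroxy-4-oxo-4H-chromen-7-yl hydrogen sulfate
Conditions: SO3·pyridine, pyridine, rt
Reagents that add atoms: sulfur trioxide pyridine complex, [O-]S(=O)(=O)[n+]1ccccc1
Why: O-Sulfation of a phenol with the sulfur trioxide–pyridine complex should take place only at the C7 hydroxyl, the one free acidic phenol, because the C5 hydroxyl is locked in a hydrogen bond to the C4 carbonyl and is known to resist sulfation and alkylation under such conditions.

Step 10
Reactants: 19 3-(benzyloxy)-2-[4-(benzyloxy)phenyl]-5-hydroxy-4-oxo-4H-chromen-7-yl hydrogen sulfate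
Product: 20 kaempferol 7-O-sulfate (3,5-dihydroxy-2-(4-hydroxyphenyl)-4-oxo-4H-chromen-7-yl hydrogen sulfate)
Conditions: H2 (1 atm), Pd/C, MeOH/THF, rt; then sulfonic acid resin (H+ form), 0 °C
Reagents that add atoms: none
Why: Palladium-catalysed hydrogenolysis should cleave both benzylic C–O bonds at room temperature while the aryl sulfate monoester and the chromone double bond stay inert, a deprotection commonly used last in flavonoid sulfate work, and brief contact with the acid resin gives the hydrogen sulfate as drawn.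

Compound list
1 | kojic acid | O=c1cc(CO)occ1O | starting material
2 | 2-bromo-3-hydroxy-6-(hydroxymethyl)-4H-pyran-4-one | O=c1cc(CO)oc(Br)c1O | intermediate
3 | 3-(benzyloxy)-2-bromo-6-(hydroxymethyl)-4H-pyran-4-one | O=c1cc(CO)oc(Br)c1OCc1ccccc1 | intermediate
4 | 4-(benzyloxy)phenylboronic acid | OB(O)c1ccc(OCc2ccccc2)cc1 | starting material
5 | 3-(benzyloxy)-2-[4-(benzyloxy)phenyl]-6-(hydroxymethyl)-4H-pyran-4-one | O=c1cc(CO)oc(-c2ccc(OCc3ccccc3)cc2)c1OCc1ccccc1 | intermediate
6 | 5-(benzyloxy)-6-[4-(benzyloxy)phenyl]-4-oxo-4H-pyran-2-carboxylic acid | O=C(O)c1cc(=O)c(OCc2ccccc2)c(-c2ccc(OCc3ccccc3)cc2)o1 | intermediate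
7 | 5-(benzyloxy)-6-[4-(benzyloxy)phenyl]-4-oxo-4H-pyran-2-carbonyl chloride | O=C(Cl)c1cc(=O)c(OCc2ccccc2)c(-c2ccc(OCc3ccccc3)cc2)o1 | intermediate (not isolated)
8 | 2-diazo-1-{5-(benzyloxy)-6-[4-(benzyloxy)phenyl]-4-oxo-4H-pyran-2-yl}ethanone | [N-]=[N+]=CC(=O)c1cc(=O)c(OCc2ccccc2)c(-c2ccc(OCc3ccccc3)cc2)o1 | intermediate
9 | lithium acetylide ethylenediamine complex | [Li]C#C.NCCN | starting material
10 | triisopropylsilyl trifluoromethanesulfonate | CC(C)[Si](C(C)C)(C(C)C)OS(=O)(=O)C(F)(F)F | starting material
11 | lithium ethynolate | [Li]OC#C | intermediate (not isolated)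
12 | (triisopropylsilyloxy)acetylene | C#CO[Si](C(C)C)(C(C)C)C(C)C | intermediate
13 | 2-{5-(benzyloxy)-6-[4-(benzyloxy)phenyl]-4-oxo-4H-pyran-2-yl}ethenone | O=C=Cc1cc(=O)c(OCc2ccccc2)c(-c2ccc(OCc3ccccc3)cc2)o1 | intermediate (not isolated)
14 | 4-{5-(benzyloxy)-6-[4-(benzyloxy)phenyl]-4-oxo-4H-pyran-2-yl}-3-(triisopropylsilyloxy)cyclobut-2-en-1-one (racemic, transient) | O=C1C=C(O[Si](C(C)C)(C(C)C)C(C)C)C1c1cc(=O)c(OCc2ccccc2)c(-c2ccc(OCc3ccccc3)cc2)o1 | intermediate (not isolated)
15 | (3E)-4-{5-(benzyloxy)-6-[4-(benzyloxy)phenyl]-4-oxo-4H-pyran-2-yl}-3-(triisopropylsilyloxy)buta-1,3-dien-1-one (pyranonyl group cis to the ketene arm) | O=C=C/C(O[Si](C(C)C)(C(C)C)C(C)C)=C\c1cc(=O)c(OCc2ccccc2)c(-c2ccc(OCc3ccccc3)cc2)o1 | intermediate (not isolated)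
16 | 3-(benzyloxy)-2-[4-(benzyloxy)phenyl]-7-(triisopropylsilyloxy)-4aH-chromene-4,5-dione (racemic, transient) | O=C1C=C(O[Si](C(C)C)(C(C)C)C(C)C)C=C2OC(-c3ccc(OCc4ccccc4)cc3)=C(OCc3ccccc3)C(=O)C12 | intermediate (not isolated)
17 | 3-(benzyloxy)-2-[4-(benzyloxy)phenyl]-5-hydroxy-7-(triisopropylsilyloxy)-4H-chromen-4-one | O=c1c(OCc2ccccc2)c(-c2ccc(OCc3ccccc3)cc2)oc2cc(O[Si](C(C)C)(C(C)C)C(C)C)cc(O)c12 | intermediate
18 | 3-(benzyloxy)-2-[4-(benzyloxy)phenyl]-5,7-dihydroxy-4H-chromen-4-one | O=c1c(OCc2ccccc2)c(-c2ccc(OCc3ccccc3)cc2)oc2cc(O)cc(O)c12 | intermediate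
19 | 3-(benzyloxy)-2-[4-(benzyloxy)phenyl]-5-hydroxy-4-oxo-4H-chromen-7-yl hydrogen sulfate | O=c1c(OCc2ccccc2)c(-c2ccc(OCc3ccccc3)cc2)oc2cc(OS(=O)(=O)O)cc(O)c12 | intermediate
20 | kaempferol 7-O-sulfate | O=c1c(O)c(-c2ccc(O)cc2)oc2cc(OS(=O)(=O)O)cc(O)c12 | target

Total step count: 10. Longest linear sequence: 9 steps (steps 1–5 and 7–10, from kojic acid); step 6 is a one-step branch.

Steps most likely to fail

Step 7 (the benzannulation). The ketene may be lost to dimerisation or to attack by unreacted diazoketone before the cycloaddition. The cascade may also stall at the cyclobutenone stage or close only sluggishly onto the electron-poor pyranone, and competing light-driven hydrogen abstraction at the benzyloxy group may erode material. The fallback builds ring A by ionic, polyketide-style chemistry, sets out from 8 and comes back to the route at 18. Silver-catalysed Wolff rearrangement of 8 in aqueous THF (PhCO2Ag, Et3N; Arndt–Eistert homologation) should give {5-(benzyloxy)-6-[4-(benzyloxy)phenyl]-4-oxo-4H-pyran-2-yl}acetic acid F1. Activation with 1,1'-carbonyldiimidazole at room temperature gives 1-({5-(benzyloxy)-6-[4-(benzyloxy)phenyl]-4-oxo-4H-pyran-2-yl}acetyl)imidazole F2, which is not isolated. A Masamune–Brooks reaction with Mg(O2CCH2CO2Et)2 then gives ethyl 4-{5-(benzyloxy)-6-[4-(benzyloxy)phenyl]-4-oxo-4H-pyran-2-yl}-3-oxobutanoate F3. Treatment with Mg(OMe)2 in methanol should then effect an intramolecular Claisen condensation in which pyranone C3, the α-carbon of the extended enolate, attacks the ester. Enolisation of the resulting cyclic triketone aromatises ring A and delivers diol 18 directly, with O7 distinguished from O5 by the chelate alone.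

Step 6 (the parent siloxyalkyne). Silylation may occur on carbon instead of oxygen and lead to a silylketene, ethylenediamine may divert the silyl triflate, and the volatile terminal ynol ether may suffer 1,3-silyl shift or hydrolysis on handling. The fallback changes the alkyne partner, sets out from 10 and comes back at 17. Commercial (trimethylsilyl)acetylene is lithiated with n-BuLi, with no amine present, oxidised with t-BuOOLi as in step 6 and silylated on oxygen with 10 to give triisopropyl{[(trimethylsilyl)ethynyl]oxy}silane F4, a less volatile ynol ether with a blocked terminus. Benzannulation of F4 with 8 under the conditions of step 7 places the carbon-bound silyl group at C6 and should give 3-(benzyloxy)-2-[4-(benzyloxy)phenyl]-5-hydroxy-6-(trimethylsilyl)-7-(triisopropylsilyloxy)-4H-chromen-4-one F5. Ipso-protodesilylation of this electron-rich arylsilane with CF3CO2H in CH2Cl2 at 0 °C then returns 17.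

Step 5 (the diazoketone). The diazoalkane may add as a dipole across the electron-poor pyranone double bond, chloride may intercept the acyldiazonium stage to give loss of the diazo group, and the chlorinating agent may activate the pyranone carbonyl. The fallback avoids acid chloride and diazoalkane altogether, sets out from 6 and comes back at 8. Coupling of 6 with MeNHOMe·HCl (1,1'-carbonyldiimidazole) gives 5-(benzyloxy)-6-[4-(benzyloxy)phenyl]-N-methoxy-N-methyl-4-oxo-4H-pyran-2-carboxamide F6, and MeMgBr at −78 °C gives 6-acetyl-3-(benzyloxy)-2-[4-(benzyloxy)phenyl]-4H-pyran-4-one F7. Its lithium enolate (LiN(SiMe3)2, −78 °C) is acylated with CF3CO2CH2CF3 to 1-{5-(benzyloxy)-6-[4-(benzyloxy)phenyl]-4-oxo-4H-pyran-2-yl}-4,4,4-trifluorobutane-1,3-dione F8, which is not isolated. Deacylative diazo transfer with MsN3, Et3N and water in MeCN then delivers 8.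

Further compounds
F1 | step 7 | {5-(benzyloxy)-6-[4-(benzyloxy)phenyl]-4-oxo-4H-pyran-2-yl}acetic acid | OC(=O)Cc1cc(=O)c(OCc2ccccc2)c(-c2ccc(OCc3ccccc3)cc2)o1
F2 | step 7 | 1-({5-(benzyloxy)-6-[4-(benzyloxy)phenyl]-4-oxo-4H-pyran-2-yl}acetyl)imidazole | O=C(Cc1cc(=O)c(OCc2ccccc2)c(-c2ccc(OCc3ccccc3)cc2)o1)n1ccnc1
F3 | step 7 | ethyl 4-{5-(benzyloxy)-6-[4-(benzyloxy)phenyl]-4-oxo-4H-pyran-2-yl}-3-oxobutanoate | CCOC(=O)CC(=O)Cc1cc(=O)c(OCc2ccccc2)c(-c2ccc(OCc3ccccc3)cc2)o1
F4 | step 6 | triisopropyl{[(trimethylsilyl)ethynyl]oxy}silane | C[Si](C)(C)C#CO[Si](C(C)C)(C(C)C)C(C)C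
F5 | step 6 | 3-(benzyloxy)-2-[4-(benzyloxy)phenyl]-5-hydroxy-6-(trimethylsilyl)-7-(triisopropylsilyloxy)-4H-chromen-4-one | O=c1c(OCc2ccccc2)c(-c2ccc(OCc3ccccc3)cc2)oc2cc(O[Si](C(C)C)(C(C)C)C(C)C)c([Si](C)(C)C)c(O)c12
F6 | step 5 | 5-(benzyloxy)-6-[4-(benzyloxy)phenyl]-N-methoxy-N-methyl-4-oxo-4H-pyran-2-carboxamide | CON(C)C(=O)c1cc(=O)c(OCc2ccccc2)c(-c2ccc(OCc3ccccc3)cc2)o1
F7 | step 5 | 6-acetyl-3-(benzyloxy)-2-[4-(benzyloxy)phenyl]-4H-pyran-4-one | CC(=O)c1cc(=O)c(OCc2ccccc2)c(-c2ccc(OCc3ccccc3)cc2)o1
F8 | step 5 | 1-{5-(benzyloxy)-6-[4-(benzyloxy)phenyl]-4-oxo-4H-pyran-2-yl}-4,4,4-trifluorobutane-1,3-dione | O=C(CC(=O)C(F)(F)F)c1cc(=O)c(OCc2ccccc2)c(-c2ccc(OCc3ccccc3)cc2)o1
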